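**Retrosynthetic overview**

1. Target 27 comes from the octabenzyl ether 26 by one global hydrogenolysis.
2. Key disconnection: the lower pyran ring of 26 is cut at O1–C8a and at C4–C4a. This gives the 4-arylflavan 21 (the complete upper unit, whose 4-aryl group is the future lower ring A with F on C8a and Br on C4a) and the C2–C3–C4 aldehyde 22.
3. Enabling feature: in the lower unit, O1 (on C8a) and the carbinol carbon C4 (on C4a) sit on neighbouring carbons of the 7,8-dioxygenated ring A, and O1 is the benzylic oxygen of an all-cis C2–C3–C4 triol chain. A 2-fluoroaryl-metal (C4a nucleophile, C8a electrophile) and a 3-oxy-aldehyde (C4 electrophile, C2–O nucleophile) are therefore polarity-matched partners for a [4+2]-type annulation that leaves C2 and C3 (from a syn-aldol) untouched.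
4. The interflavan bond C4(upper)–C6(lower) and the upper C3–O bond come from a Cu/Pd syn-arylboration of the (2R)-flav-3-ene 14 with aryl iodide 18, which fixes 2,3-trans-3,4-cis.
5. Ring order: upper pyran ring (from daphnetin, steps 5–7), then C4–C6 bond and upper C3–O (steps 11–12), then lower pyran ring (step 15).

Key step: step 15

Remark: flavan numbering (O1, C2, C3, C4, C4a–C8a) is used for each unit. The CIP label of the upper C4 is S in 19–21 and 26 and R in 27; the spatial arrangement is the same, only the priorities of the two aryl branches swap.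

**Route**

Step 1
Reactants: 1 (S)-4-benzyl-1,3-oxazolidin-2-one; 2 (benzyloxy)acetyl chloride
Product: 3 (S)-4-benzyl-3-[(benzyloxy)acetyl]-1,3-oxazolidin-2-one
Conditions: n-BuLi, THF, −78 °C; then 2, −78 → 0 °C
Reagents that add atoms: none
Why: N-acylation of the lithiated oxazolidinone by the acid chloride (loading of the Evans auxiliary); no stereocentre is formed.

Step 2
Reactants: 3 (S)-4-benzyl-3-[(benzyloxy)acetyl]-1,3-oxazolidin-2-one; 4 4-(benzyloxy)benzaldehyde
Product: 5 (4S)-4-benzyl-3-[(2S,3R)-2-(benzyloxy)-3-[4-(benzyloxy)phenyl]-3-hydroxypropanoyl]-1,3-oxazolidin-2-one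
Conditions: Bu2BOTf, Et3N, CH2Cl2, −78 → 0 °C; then H2O2, MeOH, pH 7 buffer
Reagents that add atoms: none
Why: Evans syn-aldol reaction: the (Z)-boron enolate reacts through a Zimmerman–Traxler chair on the face opposite the benzyl group of the auxiliary, which should set 2S,3R (the future C3 and C2 of the lower unit, 2,3-cis).

Step 3
Reactants: 5 the syn-aldol adduct
Product: 6 (2S,3R)-2-(benzyloxy)-3-[4-(benzyloxy)phenyl]-3-hydroxy-N-methoxy-N-methylpropanamide
Conditions: MeNH(OMe)·HCl, AlMe3, CH2Cl2, −20 → 0 °C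
Reagents that add atoms: N,O-dimethylhydroxylamine hydrochloride, CNOC.Cl
Why: Transamination with the aluminium amide of N,O-dimethylhydroxylamine (Weinreb amide synthesis), assisted by the free β-hydroxyl; the two stereocentres are not touched.

Step 4
Reactants: 6 the β-hydroxy Weinreb amide
Product: 7 (2S,3R)-2-(benzyloxy)-3-[4-(benzyloxy)phenyl]-N-methoxy-N-methyl-3-[(triethylsilyl)oxy]propanamide
Conditions: Et3SiCl, imidazole, DMF, 0 → 25 °C
Reagents that add atoms: chlorotriethylsilane, CC[Si](Cl)(CC)CC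
Why: Silylation of the secondary benzylic alcohol; the triethylsilyl group is stable to i-Bu2AlH but is cleaved by alkoxide, as step 15 needs.

Step 5
Reactants: 8 7,8-dihydroxycoumarin (daphnetin)
Product: 9 7,8-bis(benzyloxy)-2H-chromen-2-one
Conditions: BnBr, K2CO3, DMF, 60 °C
Reagents that add atoms: benzyl bromide, BrCc1ccccc1
Why: Williamson ether synthesis on both phenols; the lactone survives carbonate in DMF.

Step 6
Reactants: 9 7,8-bis(benzyloxy)-2H-chromen-2-one
Product: 11 7,8-bis(benzyloxy)-2-ethoxy-2H-chromene (racemic), via lactol 10 (not isolated)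
Conditions: i-Bu2AlH, CH2Cl2, −78 °C; then EtOH, PPTS, 25 °C
Reagents that add atoms: ethanol, CCO
Why: Partial reduction of the coumarin lactone to the lactol and acid-catalysed acetalization through the 1-benzopyrylium ion; the acetal carbon is racemic and is re-set in step 7.

Step 7
Reactants: 11 7,8-bis(benzyloxy)-2-ethoxy-2H-chromene; 12 [4-(benzyloxy)phenyl]boronic acid
Product: 14 (2R)-7,8-bis(benzyloxy)-2-[4-(benzyloxy)phenyl]-2H-chromene, via diethyl arylboronate 13 (not isolated)
Conditions: 12, EtOH, toluene, 4 Å MS (gives 13); then 11, tartaric acid-derived α,β-dihydroxy carboxylic acid catalyst (5 mol%), Ce(OTf)4 (5 mol%), EtOAc, −20 °C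
Reagents that add atoms: none
Why: Enantioselective addition of an aryl boronate to the benzopyrylium ion generated from the chromene acetal (chiral Brønsted acid/Lewis acid catalysis, a Petasis-type reaction known for 2-ethoxy-2H-chromenes); the chiral dioxaborolane formed with the catalyst delivers the aryl group to one face of C2, and the catalyst antipode that gives 2R is used.

Step 8
Reactants: 15 3-fluorobenzene-1,2-diol (3-fluorocatechol)
Product: 16 1,2-bis(benzyloxy)-3-fluorobenzene
Conditions: BnBr, K2CO3, DMF, 60 °C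
Reagents that add atoms: benzyl bromide, BrCc1ccccc1
Why: Williamson ether synthesis.

Step 9
Reactants: 16 1,2-bis(benzyloxy)-3-fluorobenzene
Product: 17 1-bromo-3,4-bis(benzyloxy)-2-fluorobenzene
Conditions: NBS, MeCN, 0 → 25 °C, dark
Reagents that add atoms: N-bromosuccinimide, O=C1CCC(=O)N1Br
Why: Electrophilic aromatic bromination para to the terminal, coplanar benzyloxy group, the strongest director; the central benzyloxy group is twisted out of conjugation and fluorine directs only weakly.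

Step 10
Reactants: 17 1-bromo-3,4-bis(benzyloxy)-2-fluorobenzene
Product: 18 1-bromo-3,4-bis(benzyloxy)-2-fluoro-5-iodobenzene
Conditions: NIS, CF3CO2H (cat.), MeCN, 25 °C
Reagents that add atoms: N-iodosuccinimide, O=C1CCC(=O)N1I
Why: Electrophilic aromatic iodination at the position ortho to the coplanar benzyloxy group and para to fluorine; the other free position (para to the twisted benzyloxy group, ortho to bromine) should react more slowly.

Step 11
Reactants: 14 (2R)-7,8-bis(benzyloxy)-2-[4-(benzyloxy)phenyl]-2H-chromene; 18 1-bromo-3,4-bis(benzyloxy)-2-fluoro-5-iodobenzene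
Product: 19 2-{(2R,3R,4S)-7,8-bis(benzyloxy)-2-[4-(benzyloxy)phenyl]-4-[2,3-bis(benzyloxy)-5-bromo-4-fluorophenyl]chroman-3-yl}-4,4,5,5-tetramethyl-1,3,2-dioxaborolane (2,3-trans-3,4-cis)
Conditions: B2pin2, (SIMes)CuCl (cat.), Pd(OAc)2/RuPhos (cat.), NaOt-Bu, toluene/THF, 25 °C
Reagents that add atoms: bis(pinacolato)diboron, CC1(C)OB(OC1(C)C)B1OC(C)(C)C(C)(C)O1
Why: Cu/Pd-cocatalysed syn-1,2-arylboration of a cyclic styrenyl alkene: borylcupration puts copper on benzylic C4 and boron on C3 from the face anti to the C2 aryl group, zerovalent palladium inserts into the C–I bond only, and stereoretentive Cu-to-Pd transmetalation with reductive elimination places the aryl group cis to boron.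

Step 12
Reactants: 19 the C3 boronate
Product: 20 (2S,3R,4S)-7,8-bis(benzyloxy)-2-[4-(benzyloxy)phenyl]-4-[2,3-bis(benzyloxy)-5-bromo-4-fluorophenyl]chroman-3-ol
Conditions: H2O2, NaOH, THF/H2O, 0 °C
Reagents that add atoms: hydrogen peroxide, OO
Why: Oxidation of the secondary alkyl boronate with basic hydrogen peroxide, which goes with retention at C3 by 1,2-migration.

Step 13
Reactants: 20 the 4-arylflavan-3-ol
Product: 21 (2S,3R,4S)-3,7,8-tris(benzyloxy)-2-[4-(benzyloxy)phenyl]-4-[2,3-bis(benzyloxy)-5-bromo-4-fluorophenyl]chromane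
Conditions: NaH, BnBr, Bu4NI (cat.), DMF, 0 → 25 °C
Reagents that add atoms: benzyl bromide, BrCc1ccccc1
Why: Williamson etherification of the secondary alkoxide; it removes the only acidic proton before the organolithium step.

Step 14
Reactants: 7 the silylated Weinreb amide
Product: 22 (2S,3R)-2-(benzyloxy)-3-[4-(benzyloxy)phenyl]-3-[(triethylsilyl)oxy]propanal
Conditions: i-Bu2AlH, THF, −78 °C; Rochelle salt work-up
Reagents that add atoms: none
Why: Reduction of the Weinreb amide stops at the chelated tetrahedral intermediate and gives the aldehyde on work-up, without epimerization of the α-alkoxy centre at −78 °C.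

Step 15
Reactants: 21 the aryl bromide; 22 the aldehyde
Product: 26 (2R,3R,4R)-3,7,8-tris(benzyloxy)-2-[4-(benzyloxy)phenyl]-6-{(2S,3R,4S)-3,7,8-tris(benzyloxy)-2-[4-(benzyloxy)phenyl]chroman-4-yl}chroman-4-ol, via aryllithium 23 (not isolated), via aryltitanium triisopropoxide 24 (not isolated), via titanium alkoxide adduct 25 (not isolated)
Conditions: n-BuLi, THF, −78 °C; ClTi(Oi-Pr)3, −78 → −40 °C; 22, −40 → −10 °C; then KOt-Bu, DMPU, 55 °C
Reagents that add atoms: none
Why: Proposed new method: Br/Li exchange and transmetalation give the 2-fluoroaryl-titanium 24, which adds to the aldehyde carbon of 22 (bond C4a–C4); potassium tert-butoxide then removes the triethylsilyl group from the C2 oxygen, and the freed secondary alkoxide displaces the ortho-fluoride on C8a by addition–elimination (bond O1–C8a), so that the arene reacts as a 1,2-dipole and the chain as its complement in a formal [4+2] annulation. The closest known reactions are additions of 2-fluoroaryl-metal reagents to carbonyl compounds followed by intramolecular SNAr of the resulting alkoxides, and base-mediated cyclization of 3-(2-fluoroaryl)propanols to chromans; what is new is the one-pot use on a non-activated, electron-rich fluoroarene with a silyl-masked β-oxygen to give a flavan-3,4-diol. The pyran ring closes by 6-exo attack of oxygen on the aromatic carbon through a Meisenheimer-type transition state; the C4 alkoxide could only form a four-membered ring and the C3 oxygen is blocked as its benzyl ether, so only the six-membered ring can form, and no aryne can arise because both positions ortho to fluorine are substituted. C2 and C3 are carried over unchanged from the aldol (retention, 2,3-cis), and the new C4 centre is set by Felkin–Anh addition of the non-chelating aryltitanium reagent anti to the C3 benzyloxy group, which is 3,4-anti in the chain and 3,4-cis in the ring. The step needs site-selective metalation, which the single C–Br bond of 21 secures, and tolerance of the upper unit to alkoxide base, which should follow from full O-benzylation and the hindered, weakly acidic C4–H.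

Step 16
Reactants: 26 the octabenzyl ether
Product: 27 (2R,3R,4R)-2-(4-hydroxyphenyl)-6-[(2S,3R,4R)-3,7,8-trihydroxy-2-(4-hydroxyphenyl)chroman-4-yl]chromane-3,4,7,8-tetrol (CNP0391561.7)
Conditions: H2 (1 atm), Pd(OH)2/C, THF/MeOH, 25 °C
Reagents that add atoms: none
Why: Hydrogenolysis of the eight benzyl ethers under neutral conditions; the diarylmethine C4–C6 bond and, in the absence of acid, the free benzylic C4 hydroxyl should survive.

**Compound list**

1 | (S)-4-benzyl-1,3-oxazolidin-2-one | O=C1OC[C@H](Cc2ccccc2)N1 | starting material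
2 | (benzyloxy)acetyl chloride | O=C(Cl)COCc1ccccc1 | starting material
3 | (S)-4-benzyl-3-[(benzyloxy)acetyl]-1,3-oxazolidin-2-one | O=C1OC[C@H](Cc2ccccc2)N1C(=O)COCc1ccccc1 | intermediate
4 | 4-(benzyloxy)benzaldehyde | O=Cc1ccc(OCc2ccccc2)cc1 | starting material
5 | (4S)-4-benzyl-3-[(2S,3R)-2-(benzyloxy)-3-[4-(benzyloxy)phenyl]-3-hydroxypropanoyl]-1,3-oxazolidin-2-one | O=C1OC[C@H](Cc2ccccc2)N1C(=O)[C@@H](OCc1ccccc1)[C@H](O)c1ccc(OCc2ccccc2)cc1 | intermediate
6 | (2S,3R)-2-(benzyloxy)-3-[4-(benzyloxy)phenyl]-3-hydroxy-N-methoxy-N-methylpropanamide | CON(C)C(=O)[C@@H](OCc1ccccc1)[C@H](O)c1ccc(OCc2ccccc2)cc1 | intermediate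
7 | (2S,3R)-2-(benzyloxy)-3-[4-(benzyloxy)phenyl]-N-methoxy-N-methyl-3-[(triethylsilyl)oxy]propanamide | CON(C)C(=O)[C@@H](OCc1ccccc1)[C@H](O[Si](CC)(CC)CC)c1ccc(OCc2ccccc2)cc1 | intermediate
8 | 7,8-dihydroxy-2H-chromen-2-one (daphnetin) | O=c1ccc2ccc(O)c(O)c2o1 | starting material
9 | 7,8-bis(benzyloxy)-2H-chromen-2-one | O=c1ccc2ccc(OCc3ccccc3)c(OCc3ccccc3)c2o1 | intermediate
10 | 7,8-bis(benzyloxy)-2H-chromen-2-ol (racemic lactol) | OC1C=Cc2ccc(OCc3ccccc3)c(OCc3ccccc3)c2O1 | intermediate
11 | 7,8-bis(benzyloxy)-2-ethoxy-2H-chromene (racemic) | CCOC1C=Cc2ccc(OCc3ccccc3)c(OCc3ccccc3)c2O1 | intermediate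
12 | [4-(benzyloxy)phenyl]boronic acid | OB(O)c1ccc(OCc2ccccc2)cc1 | starting material
13 | diethyl [4-(benzyloxy)phenyl]boronate | CCOB(OCC)c1ccc(OCc2ccccc2)cc1 | intermediate
14 | (2R)-7,8-bis(benzyloxy)-2-[4-(benzyloxy)phenyl]-2H-chromene | C1=Cc2ccc(OCc3ccccc3)c(OCc3ccccc3)c2O[C@H]1c1ccc(OCc2ccccc2)cc1 | intermediate
15 | 3-fluorobenzene-1,2-diol | Oc1cccc(F)c1O | starting material
16 | 1,2-bis(benzyloxy)-3-fluorobenzene | Fc1cccc(OCc2ccccc2)c1OCc1ccccc1 | intermediate
17 | 1-bromo-3,4-bis(benzyloxy)-2-fluorobenzene | Fc1c(Br)ccc(OCc2ccccc2)c1OCc1ccccc1 | intermediate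
18 | 1-bromo-3,4-bis(benzyloxy)-2-fluoro-5-iodobenzene | Fc1c(Br)cc(I)c(OCc2ccccc2)c1OCc1ccccc1 | intermediate
19 | (2R,3R,4S)-3-boryl-4-arylflavan: Bpin on C3 trans to the C2 aryl and cis to the C4 aryl (2,3-bis(benzyloxy)-5-bromo-4-fluorophenyl) | Brc1cc([C@@H]2c3ccc(OCc4ccccc4)c(OCc4ccccc4)c3O[C@@H](c3ccc(OCc4ccccc4)cc3)[C@@H]2B2OC(C)(C)C(C)(C)O2)c(OCc2ccccc2)c(OCc2ccccc2)c1F | intermediate
20 | (2S,3R,4S)-7,8-bis(benzyloxy)-2-[4-(benzyloxy)phenyl]-4-[2,3-bis(benzyloxy)-5-bromo-4-fluorophenyl]chroman-3-ol (2,3-trans-3,4-cis) | Brc1cc([C@@H]2c3ccc(OCc4ccccc4)c(OCc4ccccc4)c3O[C@@H](c3ccc(OCc4ccccc4)cc3)[C@@H]2O)c(OCc2ccccc2)c(OCc2ccccc2)c1F | intermediate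
21 | (2S,3R,4S)-3,7,8-tris(benzyloxy)-2-[4-(benzyloxy)phenyl]-4-[2,3-bis(benzyloxy)-5-bromo-4-fluorophenyl]chromane | Brc1cc([C@@H]2c3ccc(OCc4ccccc4)c(OCc4ccccc4)c3O[C@@H](c3ccc(OCc4ccccc4)cc3)[C@@H]2OCc2ccccc2)c(OCc2ccccc2)c(OCc2ccccc2)c1F | intermediate
22 | (2S,3R)-2-(benzyloxy)-3-[4-(benzyloxy)phenyl]-3-[(triethylsilyl)oxy]propanal | O=C[C@@H](OCc1ccccc1)[C@H](O[Si](CC)(CC)CC)c1ccc(OCc2ccccc2)cc1 | intermediate
23 | aryllithium from 21 (Li in place of Br) | [Li]c1cc([C@@H]2c3ccc(OCc4ccccc4)c(OCc4ccccc4)c3O[C@@H](c3ccc(OCc4ccccc4)cc3)[C@@H]2OCc2ccccc2)c(OCc2ccccc2)c(OCc2ccccc2)c1F | intermediate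
24 | aryltitanium triisopropoxide from 23 | CC(C)O[Ti](OC(C)C)(OC(C)C)c1cc([C@@H]2c3ccc(OCc4ccccc4)c(OCc4ccccc4)c3O[C@@H](c3ccc(OCc4ccccc4)cc3)[C@@H]2OCc2ccccc2)c(OCc2ccccc2)c(OCc2ccccc2)c1F | intermediate
25 | Felkin adduct as its titanium alkoxide: open-chain carbinol with the new centre (lower C4) R, C3–OBn and C2–OSiEt3 as in 22 | CC(C)O[Ti](OC(C)C)(OC(C)C)O[C@H](c1cc([C@@H]2c3ccc(OCc4ccccc4)c(OCc4ccccc4)c3O[C@@H](c3ccc(OCc4ccccc4)cc3)[C@@H]2OCc2ccccc2)c(OCc2ccccc2)c(OCc2ccccc2)c1F)[C@@H](OCc1ccccc1)[C@H](O[Si](CC)(CC)CC)c1ccc(OCc2ccccc2)cc1 | intermediate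
26 | (2R,3R,4R)-3,7,8-tris(benzyloxy)-2-[4-(benzyloxy)phenyl]-6-{(2S,3R,4S)-3,7,8-tris(benzyloxy)-2-[4-(benzyloxy)phenyl]chroman-4-yl}chroman-4-ol | c1ccccc1COc1ccc([C@H]2Oc3c(cc([C@@H]4c5ccc(OCc6ccccc6)c(OCc6ccccc6)c5O[C@@H](c5ccc(OCc6ccccc6)cc5)[C@@H]4OCc4ccccc4)c(OCc4ccccc4)c3OCc3ccccc3)[C@@H](O)[C@H]2OCc2ccccc2)cc1 | intermediate
27 | (2R,3R,4R)-2-(4-hydroxyphenyl)-6-[(2S,3R,4R)-3,7,8-trihydroxy-2-(4-hydroxyphenyl)chroman-4-yl]chromane-3,4,7,8-tetrol | Oc1ccc([C@H]2Oc3c(cc([C@@H]4c5ccc(O)c(O)c5O[C@@H](c5ccc(O)cc5)[C@@H]4O)c(O)c3O)[C@@H](O)[C@H]2O)cc1 | target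

**Step count and risks**

Total step count: 16. Longest linear sequence: 8 steps (5 → 6 → 7 → 11 → 12 → 13 → 15 → 16).

Steps most likely to fail:

1. Step 15 (proposed new method). The displacement of fluoride from the electron-rich ring may be too slow, so that base-induced degradation or hydride transfer from the titanium alkoxide to excess aldehyde competes. Felkin selectivity in the addition may also be incomplete. The fallback sets out from 21 and 7 and works at the ketone oxidation level. The aryllithium from 21 (n-BuLi, −78 °C) is added to Weinreb amide 7 to give the 2-fluoroaryl ketone F1. Buffered HF·pyridine removes the silyl group and gives the β-hydroxy ketone F2. K2CO3 in DMF at 0–25 °C closes the ring by ketone-activated SNAr, the standard chroman-4-one synthesis from 2'-fluoroaryl β-hydroxy ketones, to the 2,3-cis-3-benzyloxyflavan-4-one F3. NaBH4/CeCl3 at −78 °C then delivers hydride anti to the axial C3 benzyloxy group and comes back to the route at 26.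

2. Step 11. Palladium may also insert into the C–Br bond, copper may borylate the aryl halide directly, or the Cu-to-Pd transmetalation may go with inversion and give the 3,4-trans isomer. The fallback sets out from 14 (with 18) and separates the two events. Syn-diboration of 14 (B2pin2, Pt(dba)2 cat., toluene, 50 °C) from the face anti to the C2 aryl gives the cis-3,4-bis(boronate) F4. Stereoretentive Suzuki–Miyaura coupling of its benzylic C4 boronate with 18 (Pd(PPh3)4, Ag2O, DME, 80 °C) leaves the non-benzylic C3 boronate untouched and comes back to the route at 19.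

3. Step 16. The benzylic C4–O bond of the lower unit may be hydrogenolysed, or may ionize on traces of acid, during the long debenzylation of eight ethers. The fallback sets out from 26 and masks this hydroxyl. Silylation (TBSOTf, 2,6-lutidine, CH2Cl2, −78 °C) gives the C4 silyl ether F5. Hydrogenolysis (H2, Pd(OH)2/C, EtOAc/MeOH) gives the polyphenol silyl ether F6, whose bulky silyloxy group should resist C–O hydrogenolysis. Et3N·3HF in THF then removes the silyl group and comes back to the route at 27.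

Further compounds
F1 | step 15 | (2S,3R)-2-(benzyloxy)-3-[4-(benzyloxy)phenyl]-3-[(triethylsilyl)oxy]-1-aryl-propan-1-one, aryl = 2-fluoro-3,4-bis(benzyloxy)-5-(upper flavan-4-yl)phenyl | O=C(c1cc([C@@H]2c3ccc(OCc4ccccc4)c(OCc4ccccc4)c3O[C@@H](c3ccc(OCc4ccccc4)cc3)[C@@H]2OCc2ccccc2)c(OCc2ccccc2)c(OCc2ccccc2)c1F)[C@@H](OCc1ccccc1)[C@H](O[Si](CC)(CC)CC)c1ccc(OCc2ccccc2)cc1
F2 | step 15 | desilylated β-hydroxy ketone from F1 | O=C(c1cc([C@@H]2c3ccc(OCc4ccccc4)c(OCc4ccccc4)c3O[C@@H](c3ccc(OCc4ccccc4)cc3)[C@@H]2OCc2ccccc2)c(OCc2ccccc2)c(OCc2ccccc2)c1F)[C@@H](OCc1ccccc1)[C@H](O)c1ccc(OCc2ccccc2)cc1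
F3 | step 15 | (2R,3S)-2,3-cis-3,7,8-tris(benzyloxy)-2-[4-(benzyloxy)phenyl]-6-(upper flavan-4-yl)chroman-4-one | c1ccccc1COc1ccc([C@H]2Oc3c(cc([C@@H]4c5ccc(OCc6ccccc6)c(OCc6ccccc6)c5O[C@@H](c5ccc(OCc6ccccc6)cc5)[C@@H]4OCc4ccccc4)c(OCc4ccccc4)c3OCc3ccccc3)C(=O)[C@H]2OCc2ccccc2)cc1
F4 | step 11 | (2R,3R,4S)-7,8-bis(benzyloxy)-2-[4-(benzyloxy)phenyl]-3,4-bis(4,4,5,5-tetramethyl-1,3,2-dioxaborolan-2-yl)chromane (boryl groups cis, both trans to the C2 aryl) | CC1(C)OB(OC1(C)C)[C@@H]2c3ccc(OCc4ccccc4)c(OCc4ccccc4)c3O[C@@H](c3ccc(OCc4ccccc4)cc3)[C@@H]2B2OC(C)(C)C(C)(C)O2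
F5 | step 16 | 26 with a tert-butyldimethylsilyl group on the lower C4 oxygen (configuration unchanged) | c1ccccc1COc1ccc([C@H]2Oc3c(cc([C@@H]4c5ccc(OCc6ccccc6)c(OCc6ccccc6)c5O[C@@H](c5ccc(OCc6ccccc6)cc5)[C@@H]4OCc4ccccc4)c(OCc4ccccc4)c3OCc3ccccc3)[C@@H](O[Si](C)(C)C(C)(C)C)[C@H]2OCc2ccccc2)cc1
F6 | step 16 | 27 with a tert-butyldimethylsilyl group on the lower C4 oxygen | Oc1ccc([C@H]2Oc3c(cc([C@@H]4c5ccc(O)c(O)c5O[C@@H](c5ccc(O)cc5)[C@@H]4O)c(O)c3O)[C@@H](O[Si](C)(C)C(C)(C)C)[C@H]2O)cc1
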